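**Strategy.** The cyclohexene ring A of the decalin (C1–C2–C3=C4–C5–C10; C5 angular, C10 ring-fusion CH) is a Diels–Alder retron. In one operation an intramolecular [4+2] cycloaddition joins C1–C2 and C5–C10, closing rings A and B and setting C5 and C10. The precursor is an (E)-3,4-dimethyl-1,3-diene tethered through C6–C7–C8 to a 2-sulfolene. This temporary ring ties C1 through SO2 to the carbon that becomes the C9 methyl, activates the dienophile, forces that carbon axial (syn to the C5 methyl) and is later erased with LiAlH4 and Raney Ni. The tetramethoxyarene on C11 is finally oxidised and ring-contracted to the cyclopentenone.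

Key step: step 17

Locants used below: decalin carbons as in the target (C4 vinylic-methyl carbon, C5 angular-methyl carbon, C8 quaternary carbon bearing CH3 and C11H2, C9 the CH(CH3) carbon with methyl carbon C9a, C10 ring-fusion CH); Ar = 2,3,5,6-tetramethoxyphenyl.
Remark: the sense of induction of (S)-BINAP in step 3 is assumed to be the one established for cyclopent-2-enone.

Step 1
Reactants: 1 1,2,4,5-tetramethoxybenzene
Product: 3 (2,3,5,6-tetramethoxyphenyl)methanol, via aryllithium 2 (not isolated)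
Conditions: n-BuLi, TMEDA, THF, 0 °C; then (CH2O)n, 0 °C → rt
Reagents that add atoms: formaldehyde (as paraformaldehyde), C=O
Why: Directed ortho-lithiation removes the C–H flanked by two methoxy groups and the aryllithium adds to formaldehyde.

Step 2
Reactants: 3 (2,3,5,6-tetramethoxyphenyl)methanol
Product: 4 3-(bromomethyl)-1,2,4,5-tetramethoxybenzene
Conditions: PBr3, CH2Cl2, 0 °C
Reagents that add atoms: phosphorus tribromide, BrP(Br)Br
Why: The electron-rich benzylic alcohol is converted to the bromide through its phosphite ester (SN2 by bromide).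

Step 3
Reactants: 5 furan-2(5H)-one; 6 (E)-prop-1-en-1-ylboronic acid
Product: 7 (S)-4-[(E)-prop-1-en-1-yl]dihydrofuran-2(3H)-one
Conditions: Rh(acac)(C2H4)2 (3 mol %), (S)-BINAP, dioxane/H2O, 100 °C
Reagents that add atoms: none
Why: Hayashi–Miyaura reaction, the rhodium–BINAP-catalysed asymmetric 1,4-addition of an alkenylboronic acid to the butenolide, in which (S)-BINAP should deliver the alkenyl group to the face that gives the (S) centre (future C9).

Step 4
Reactants: 7 (S)-4-[(E)-prop-1-en-1-yl]dihydrofuran-2(3H)-one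
Product: 9 (3R,4R)-3-methyl-4-[(E)-prop-1-en-1-yl]dihydrofuran-2(3H)-one, via lithium enolate 8 (not isolated)
Conditions: LiN(i-Pr)2, THF, −78 °C; then MeI
Reagents that add atoms: iodomethane, CI
Why: Lactone enolate alkylation, with the electrophile entering anti to the propenyl group (this centre is re-enolised in step 5, so its configuration is immaterial).

Step 5
Reactants: 9 (3R,4R)-3-methyl-4-[(E)-prop-1-en-1-yl]dihydrofuran-2(3H)-one; 4 3-(bromomethyl)-1,2,4,5-tetramethoxybenzene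
Product: 11 (3R,4R)-3-methyl-4-[(E)-prop-1-en-1-yl]-3-[(2,3,5,6-tetramethoxyphenyl)methyl]dihydrofuran-2(3H)-one, via lithium enolate 10 (not isolated)
Conditions: LiN(i-Pr)2, THF, −78 °C; then 4, DMPU, −78 → −20 °C
Reagents that add atoms: none
Why: Enolate alkylation creates the quaternary centre (future C8): the benzylic bromide approaches the tetrasubstituted enolate anti to the neighbouring propenyl group, so the benzyl group ends trans and the methyl cis to it.

Step 6
Reactants: 11 (3R,4R)-3-methyl-4-[(E)-prop-1-en-1-yl]-3-[(2,3,5,6-tetramethoxyphenyl)methyl]dihydrofuran-2(3H)-one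
Product: 12 (3R,4R)-3-methyl-4-[(E)-prop-1-en-1-yl]-3-[(2,3,5,6-tetramethoxyphenyl)methyl]oxolan-2-ol (anomer mixture)
Conditions: i-Bu2AlH, CH2Cl2, −78 °C
Reagents that add atoms: none
Why: Partial reduction of the lactone stops at the lactol because the aluminium hemiacetal is stable at −78 °C.

Step 7
Reactants: 12 (3R,4R)-3-methyl-4-[(E)-prop-1-en-1-yl]-3-[(2,3,5,6-tetramethoxyphenyl)methyl]oxolan-2-ol
Product: 13 (2R,3S)-3-methyl-2-[(E)-prop-1-en-1-yl]-3-[(2,3,5,6-tetramethoxyphenyl)methyl]pent-4-en-1-ol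
Conditions: Ph3PCH3Br, KOtBu, THF, 0 → 50 °C
Reagents that add atoms: methyltriphenylphosphonium bromide, C[P+](c1ccccc1)(c1ccccc1)c1ccccc1.[Br-]
Why: Wittig methylenation of the open hydroxy-aldehyde form of the lactol installs the C8 vinyl group (C7=C6) and frees the C9a alcohol.

Step 8
Reactants: 14 methyl 2-methyl-3-oxobutanoate
Product: 15 methyl (E)-2-methyl-3-(tosyloxy)but-2-enoate
Conditions: TsCl, N-methylimidazole, Et3N, toluene, 0 °C
Reagents that add atoms: 4-methylbenzenesulfonyl chloride, Cc1ccc(cc1)S(Cl)(=O)=O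
Why: Stereoselective enol tosylation of the β-keto ester under non-chelating amine conditions gives the (E)-enol tosylate, with the tosyloxy group trans to the ester.

Step 9
Reactants: 13 (2R,3S)-3-methyl-2-[(E)-prop-1-en-1-yl]-3-[(2,3,5,6-tetramethoxyphenyl)methyl]pent-4-en-1-ol; 15 methyl (E)-2-methyl-3-(tosyloxy)but-2-enoate
Product: 17 methyl (2E,6R,7R,8E)-7-(hydroxymethyl)-2,3,6-trimethyl-6-[(2,3,5,6-tetramethoxyphenyl)methyl]deca-2,8-dienoate, via alkylborane 16 (not isolated)
Conditions: 9-BBN-H (2.3 equiv), THF, rt; then 15, Pd(dppf)Cl2 (5 mol %), K3PO4, DMF/H2O, 50 °C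
Reagents that add atoms: none
Why: Anti-Markovnikov hydroboration selects the terminal vinyl group over the internal propenyl alkene, and the B-alkyl Suzuki–Miyaura coupling retains the enol tosylate geometry, which fixes the (E)-tetrasubstituted C4=C5 alkene.

Step 10
Reactants: 17 methyl (2E,6R,7R,8E)-7-(hydroxymethyl)-2,3,6-trimethyl-6-[(2,3,5,6-tetramethoxyphenyl)methyl]deca-2,8-dienoate
Product: 19 methyl (2E,6R,7R,8E)-7-{[(2-hydroxyethyl)sulfanyl]methyl}-2,3,6-trimethyl-6-[(2,3,5,6-tetramethoxyphenyl)methyl]deca-2,8-dienoate, via mesylate 18 (not isolated)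
Conditions: MsCl, Et3N, CH2Cl2, 0 °C; then HSCH2CH2OH, Cs2CO3, DMF, 50 °C
Reagents that add atoms: 2-sulfanylethanol, OCCS
Why: Mesylation followed by SN2 displacement with the soft thiolate at the primary carbon C9a forms the C9a–S bond.

Step 11
Reactants: 19 methyl (2E,6R,7R,8E)-7-{[(2-hydroxyethyl)sulfanyl]methyl}-2,3,6-trimethyl-6-[(2,3,5,6-tetramethoxyphenyl)methyl]deca-2,8-dienoate
Product: 20 methyl (2E,6R,7R,8E)-7-{[(2-hydroxyethyl)sulfonyl]methyl}-2,3,6-trimethyl-6-[(2,3,5,6-tetramethoxyphenyl)methyl]deca-2,8-dienoate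
Conditions: 30% H2O2, (NH4)6Mo7O24·4H2O (cat.), EtOH, 0 °C → rt
Reagents that add atoms: hydrogen peroxide, OO
Why: Molybdate-catalysed peroxide oxidation takes the sulfide to the sulfone and should leave the isolated alkene, the electron-poor enoate and the arene untouched.

Step 12
Reactants: 20 methyl (2E,6R,7R,8E)-7-{[(2-hydroxyethyl)sulfonyl]methyl}-2,3,6-trimethyl-6-[(2,3,5,6-tetramethoxyphenyl)methyl]deca-2,8-dienoate
Product: 22 methyl (2E,6R,7R,8E)-7-[(ethenesulfonyl)methyl]-2,3,6-trimethyl-6-[(2,3,5,6-tetramethoxyphenyl)methyl]deca-2,8-dienoate, via mesylate 21 (not isolated)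
Conditions: MsCl, Et3N (3 equiv), CH2Cl2, 0 °C → rt
Reagents that add atoms: none
Why: Mesylation of the β-hydroxy sulfone is followed by E1cB elimination to the vinyl sulfone.

Step 13
Reactants: 22 methyl (2E,6R,7R,8E)-7-[(ethenesulfonyl)methyl]-2,3,6-trimethyl-6-[(2,3,5,6-tetramethoxyphenyl)methyl]deca-2,8-dienoate
Product: 23 methyl (2E,6R)-6-[(3R)-1,1-dioxo-2,3-dihydrothiophen-3-yl]-2,3,6-trimethyl-7-(2,3,5,6-tetramethoxyphenyl)hept-2-enoate
Conditions: second-generation Grubbs catalyst, RuCl2(=CHPh)(PCy3)(H2IMes) (5 mol %), toluene, 80 °C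
Reagents that add atoms: none
Why: Ring-closing metathesis between the vinyl sulfone and the propenyl group closes the five-membered 2-sulfolene with loss of propene, the tetrasubstituted enoate being inert.

Step 14
Reactants: 23 methyl (2E,6R)-6-[(3R)-1,1-dioxo-2,3-dihydrothiophen-3-yl]-2,3,6-trimethyl-7-(2,3,5,6-tetramethoxyphenyl)hept-2-enoate
Product: 24 (2E,6R)-6-[(3R)-1,1-dioxo-2,3-dihydrothiophen-3-yl]-2,3,6-trimethyl-7-(2,3,5,6-tetramethoxyphenyl)hept-2-en-1-ol
Conditions: i-Bu2AlH (3 equiv), CH2Cl2, −78 °C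
Reagents that add atoms: none
Why: 1,2-Reduction of the enoate to the allylic alcohol occurs under non-basic conditions that spare the sulfolene and its allylic C9–H.

Step 15
Reactants: 24 (2E,6R)-6-[(3R)-1,1-dioxo-2,3-dihydrothiophen-3-yl]-2,3,6-trimethyl-7-(2,3,5,6-tetramethoxyphenyl)hept-2-en-1-ol
Product: 25 (2E,6R)-6-[(3R)-1,1-dioxo-2,3-dihydrothiophen-3-yl]-2,3,6-trimethyl-7-(2,3,5,6-tetramethoxyphenyl)hept-2-enal
Conditions: MnO2, CH2Cl2, rt
Reagents that add atoms: none
Why: Neutral, chemoselective oxidation of the allylic alcohol gives the enal without touching the alkene geometry.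

Step 16
Reactants: 25 (2E,6R)-6-[(3R)-1,1-dioxo-2,3-dihydrothiophen-3-yl]-2,3,6-trimethyl-7-(2,3,5,6-tetramethoxyphenyl)hept-2-enal
Product: 26 (3R)-3-[(2R,5E)-2,5,6-trimethyl-1-(2,3,5,6-tetramethoxyphenyl)octa-5,7-dien-2-yl]-2,3-dihydrothiophene 1,1-dioxide
Conditions: CH2I2, Zn, Ti(OiPr)4, THF, rt
Reagents that add atoms: diiodomethane, ICI
Why: Takai methylenation with the non-basic gem-dizinc/titanium reagent converts the enal into the terminal diene without epimerising C9 or isomerising the sulfolene.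

Step 17
Reactants: 26 (3R)-3-[(2R,5E)-2,5,6-trimethyl-1-(2,3,5,6-tetramethoxyphenyl)octa-5,7-dien-2-yl]-2,3-dihydrothiophene 1,1-dioxide
Product: 27 tricyclic sulfone (trans-fused octalin with SO2 bridging C1 and C9a)
Conditions: BHT (cat.), toluene, 170 °C, sealed tube
Reagents that add atoms: none
Why: Thermal, concerted but asynchronous normal-demand [4+2] cycloaddition of the electron-rich tetrasubstituted diene (C2=C3–C4=C5) to the cyclic vinyl sulfone (C10=C1), the closest known reaction type being the intramolecular Diels–Alder reaction of sulfonyl-activated deca-1,7,9-trienes. Ring A is closed by the cycloaddition itself and ring B (C5–C6–C7–C8–C9–C10) by the three-carbon tether in a chair-like anti (exo-sulfonyl) array that leads to the trans ring fusion. C10 and the transient C1 centre follow from suprafacial addition to the only face of the sulfolene that the tether can reach, the face bearing C8, so that H-9 and H-10 end syn. C5 is fixed by the (E)-diene geometry (tether outside, methyl inside) together with the anti mode, which places the C5 methyl anti to H-10. The step needs the trans fusion and an axial C9a syn to the C5 methyl: the nearly planar sulfolene keeps C9a eclipsed with C1, which a chair-like tether can accommodate only in the anti mode with C9a axial, and the C8 configuration from step 5 then puts the C8 methyl axial and C11 equatorial. The main competitors are a [1,5]-hydrogen shift of the (Z)-methyl diene and steric retardation at the quaternary terminus.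

Step 18
Reactants: 27 tricyclic sulfone
Product: 28 tricyclic thiolane (S bridging C1 and C9a)
Conditions: LiAlH4, THF/Et2O, reflux
Reagents that add atoms: none
Why: Five-membered cyclic sulfones are reduced to the sulfides by LiAlH4, and the alkene and arene are inert.

Step 19
Reactants: 28 tricyclic thiolane
Product: 29 3-{[(1R,2R,4aS,8aS)-1,2,4a,5-tetramethyl-1,2,3,4,4a,7,8,8a-octahydronaphthalen-2-yl]methyl}-1,2,4,5-tetramethoxybenzene
Conditions: Raney Ni (W-2, deactivated with acetone), EtOH, 60 °C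
Reagents that add atoms: none
Why: Raney nickel hydrogenolysis of both C–S bonds leaves C1 as CH2 and C9a as the axial C9 methyl, and the hindered trisubstituted alkene should survive on the deactivated catalyst.

Step 20
Reactants: 29 3-{[(1R,2R,4aS,8aS)-1,2,4a,5-tetramethyl-1,2,3,4,4a,7,8,8a-octahydronaphthalen-2-yl]methyl}-1,2,4,5-tetramethoxybenzene
Product: 30 2,5-dimethoxy-3-{[(1R,2R,4aS,8aS)-1,2,4a,5-tetramethyl-1,2,3,4,4a,7,8,8a-octahydronaphthalen-2-yl]methyl}cyclohexa-2,5-diene-1,4-dione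
Conditions: (NH4)2Ce(NO3)6, MeCN/H2O, 0 °C
Reagents that add atoms: water, O
Why: Oxidative demethylation of a para-dimethoxy pair by tetravalent cerium (two one-electron oxidations, with water supplying the carbonyl oxygens) gives the 2,5-dimethoxy-1,4-benzoquinone, either para pair leading to the same quinone.

Step 21
Reactants: 30 2,5-dimethoxy-3-{[(1R,2R,4aS,8aS)-1,2,4a,5-tetramethyl-1,2,3,4,4a,7,8,8a-octahydronaphthalen-2-yl]methyl}cyclohexa-2,5-diene-1,4-dione
Product: 31 2-hydroxy-5-methoxy-3-{[(1R,2R,4aS,8aS)-1,2,4a,5-tetramethyl-1,2,3,4,4a,7,8,8a-octahydronaphthalen-2-yl]methyl}cyclohexa-2,5-diene-1,4-dione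
Conditions: KOH, MeOH/H2O, rt; then aq. HCl
Reagents that add atoms: potassium hydroxide, [K+].[OH-]
Why: Addition–elimination of hydroxide at the vinylogous ester is expected to exchange the methoxy group flanked by the C11 side chain (twisted out of conjugation), as is usual for 3-alkyl-2,5-dimethoxyquinones, and the product is protected from further attack as its anion.

Step 22
Reactants: 31 2-hydroxy-5-methoxy-3-{[(1R,2R,4aS,8aS)-1,2,4a,5-tetramethyl-1,2,3,4,4a,7,8,8a-octahydronaphthalen-2-yl]methyl}cyclohexa-2,5-diene-1,4-dione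
Product: 32 dysidenone B
Conditions: Cu(OTf)2 (10 mol %), t-Bu-box (12 mol %, the enantiomer that gives the (R) carbinol centre), MeOH/CH2Cl2, 4 Å MS, rt
Reagents that add atoms: methanol, CO
Why: Proposed new method: the hydroxyquinone should react through its ortho-quinonoid tautomer (4-hydroxy-1,2-dione), whose vicinal dicarbonyl chelates the chiral divalent copper bisoxazoline complex; methanol adds to the C1 carbonyl and the ring CH= carbon (C6) shifts to the copper-bound C2 carbonyl (benzilic ester rearrangement with ring contraction), the ligand shielding one face of C2 so that the carbinol centre forms as (R), and the resulting enol is protonated from the hydroxyl-bearing face, anti to the ester, which gives the (S) side-chain centre cis to the ester; the closest known reaction type is the copper–bisoxazoline-catalysed enantioselective benzilic ester rearrangement of 1,2-diketones.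

**Compound list**

1 | 1,2,4,5-tetramethoxybenzene | COc1cc(OC)c(OC)cc1OC | starting material
2 | (2,3,5,6-tetramethoxyphenyl)lithium | [Li]c1c(OC)c(OC)cc(OC)c1OC | intermediate
3 | (2,3,5,6-tetramethoxyphenyl)methanol | OCc1c(OC)c(OC)cc(OC)c1OC | intermediate
4 | 3-(bromomethyl)-1,2,4,5-tetramethoxybenzene | BrCc1c(OC)c(OC)cc(OC)c1OC | intermediate
5 | furan-2(5H)-one | O=C1OCC=C1 | starting material
6 | (E)-prop-1-en-1-ylboronic acid | C/C=C/B(O)O | starting material
7 | (S)-4-[(E)-prop-1-en-1-yl]dihydrofuran-2(3H)-one | C/C=C/[C@H]1COC(=O)C1 | intermediate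
8 | lithium enolate of 7 | C/C=C/[C@H]1COC(O[Li])=C1 | intermediate
9 | (3R,4R)-3-methyl-4-[(E)-prop-1-en-1-yl]dihydrofuran-2(3H)-one (methyl trans to propenyl) | C/C=C/[C@H]1COC(=O)[C@@H]1C | intermediate
10 | lithium enolate of 9 | C/C=C/[C@H]1COC(O[Li])=C1C | intermediate
11 | (3R,4R)-3-methyl-4-[(E)-prop-1-en-1-yl]-3-[(2,3,5,6-tetramethoxyphenyl)methyl]dihydrofuran-2(3H)-one (benzyl trans to propenyl) | O=C1OC[C@H](/C=C/C)[C@@]1(C)Cc1c(OC)c(OC)cc(OC)c1OC | intermediate
12 | (3R,4R)-3-methyl-4-[(E)-prop-1-en-1-yl]-3-[(2,3,5,6-tetramethoxyphenyl)methyl]oxolan-2-ol (anomer mixture) | OC1OC[C@H](/C=C/C)[C@@]1(C)Cc1c(OC)c(OC)cc(OC)c1OC | intermediate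
13 | (2R,3S)-3-methyl-2-[(E)-prop-1-en-1-yl]-3-[(2,3,5,6-tetramethoxyphenyl)methyl]pent-4-en-1-ol | C=C[C@](C)(Cc1c(OC)c(OC)cc(OC)c1OC)[C@H](CO)/C=C/C | intermediate
14 | methyl 2-methyl-3-oxobutanoate | COC(=O)C(C)C(C)=O | starting material
15 | methyl (E)-2-methyl-3-[(4-methylbenzenesulfonyl)oxy]but-2-enoate | COC(=O)/C(C)=C(\C)OS(=O)(=O)c1ccc(C)cc1 | intermediate
16 | 9-BBN alkylborane of 13 (boron on C6, C9a–OH as its 9-BBN borinate, C8 and C9 as in 13) | B1(CC[C@](C)(Cc2c(OC)c(OC)cc(OC)c2OC)[C@H](COB2C3CCCC2CCC3)/C=C/C)C2CCCC1CCC2 | intermediate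
17 | methyl (2E,6R,7R,8E)-7-(hydroxymethyl)-2,3,6-trimethyl-6-[(2,3,5,6-tetramethoxyphenyl)methyl]deca-2,8-dienoate | COC(=O)/C(C)=C(\C)CC[C@](C)(Cc1c(OC)c(OC)cc(OC)c1OC)[C@H](CO)/C=C/C | intermediate
18 | methanesulfonate of 17 | COC(=O)/C(C)=C(\C)CC[C@](C)(Cc1c(OC)c(OC)cc(OC)c1OC)[C@H](COS(C)(=O)=O)/C=C/C | intermediate
19 | methyl (2E,6R,7R,8E)-7-{[(2-hydroxyethyl)sulfanyl]methyl}-2,3,6-trimethyl-6-[(2,3,5,6-tetramethoxyphenyl)methyl]deca-2,8-dienoate | COC(=O)/C(C)=C(\C)CC[C@](C)(Cc1c(OC)c(OC)cc(OC)c1OC)[C@H](CSCCO)/C=C/C | intermediate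
20 | methyl (2E,6R,7R,8E)-7-{[(2-hydroxyethyl)sulfonyl]methyl}-2,3,6-trimethyl-6-[(2,3,5,6-tetramethoxyphenyl)methyl]deca-2,8-dienoate | COC(=O)/C(C)=C(\C)CC[C@](C)(Cc1c(OC)c(OC)cc(OC)c1OC)[C@H](CS(=O)(=O)CCO)/C=C/C | intermediate
21 | methanesulfonate of 20 | COC(=O)/C(C)=C(\C)CC[C@](C)(Cc1c(OC)c(OC)cc(OC)c1OC)[C@H](CS(=O)(=O)CCOS(C)(=O)=O)/C=C/C | intermediate
22 | methyl (2E,6R,7R,8E)-7-[(ethenesulfonyl)methyl]-2,3,6-trimethyl-6-[(2,3,5,6-tetramethoxyphenyl)methyl]deca-2,8-dienoate | COC(=O)/C(C)=C(\C)CC[C@](C)(Cc1c(OC)c(OC)cc(OC)c1OC)[C@H](CS(=O)(=O)C=C)/C=C/C | intermediate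
23 | methyl (2E,6R)-6-[(3R)-1,1-dioxo-2,3-dihydrothiophen-3-yl]-2,3,6-trimethyl-7-(2,3,5,6-tetramethoxyphenyl)hept-2-enoate | COC(=O)/C(C)=C(\C)CC[C@](C)(Cc1c(OC)c(OC)cc(OC)c1OC)[C@H]1C=CS(=O)(=O)C1 | intermediate
24 | (2E,6R)-6-[(3R)-1,1-dioxo-2,3-dihydrothiophen-3-yl]-2,3,6-trimethyl-7-(2,3,5,6-tetramethoxyphenyl)hept-2-en-1-ol | OC/C(C)=C(\C)CC[C@](C)(Cc1c(OC)c(OC)cc(OC)c1OC)[C@H]1C=CS(=O)(=O)C1 | intermediate
25 | (2E,6R)-6-[(3R)-1,1-dioxo-2,3-dihydrothiophen-3-yl]-2,3,6-trimethyl-7-(2,3,5,6-tetramethoxyphenyl)hept-2-enal | O=C/C(C)=C(\C)CC[C@](C)(Cc1c(OC)c(OC)cc(OC)c1OC)[C@H]1C=CS(=O)(=O)C1 | intermediate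
26 | (3R)-3-[(2R,5E)-2,5,6-trimethyl-1-(2,3,5,6-tetramethoxyphenyl)octa-5,7-dien-2-yl]-2,3-dihydrothiophene 1,1-dioxide | C=C/C(C)=C(\C)CC[C@](C)(Cc1c(OC)c(OC)cc(OC)c1OC)[C@H]1C=CS(=O)(=O)C1 | intermediate
27 | tricyclic sulfone: the trans-fused octalin of 29 with C1 and C9a bridged by SO2 (sulfolane cis-fused at C9–C10 and C10–C1; H-1, H-9 and H-10 mutually syn and anti to the C5 methyl; C8 as in 29) | COc1cc(OC)c(OC)c(C[C@@]2(C)CC[C@]3(C)C(C)=CC[C@@H]4[C@H]3[C@H]2CS4(=O)=O)c1OC | intermediate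
28 | tricyclic thiolane: as 27 with S in place of SO2 | COc1cc(OC)c(OC)c(C[C@@]2(C)CC[C@]3(C)C(C)=CC[C@@H]4[C@H]3[C@H]2CS4)c1OC | intermediate
29 | 3-{[(1R,2R,4aS,8aS)-1,2,4a,5-tetramethyl-1,2,3,4,4a,7,8,8a-octahydronaphthalen-2-yl]methyl}-1,2,4,5-tetramethoxybenzene | COc1cc(OC)c(OC)c(C[C@@]2(C)CC[C@]3(C)C(C)=CCC[C@H]3[C@H]2C)c1OC | intermediate
30 | 2,5-dimethoxy-3-{[(1R,2R,4aS,8aS)-1,2,4a,5-tetramethyl-1,2,3,4,4a,7,8,8a-octahydronaphthalen-2-yl]methyl}cyclohexa-2,5-diene-1,4-dione | COC1=CC(=O)C(OC)=C(C[C@@]2(C)CC[C@]3(C)C(C)=CCC[C@H]3[C@H]2C)C1=O | intermediate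
31 | 2-hydroxy-5-methoxy-3-{[(1R,2R,4aS,8aS)-1,2,4a,5-tetramethyl-1,2,3,4,4a,7,8,8a-octahydronaphthalen-2-yl]methyl}cyclohexa-2,5-diene-1,4-dione | COC1=CC(=O)C(O)=C(C[C@@]2(C)CC[C@]3(C)C(C)=CCC[C@H]3[C@H]2C)C1=O | intermediate
32 | dysidenone B, methyl (1R,5S)-1-hydroxy-3-methoxy-4-oxo-5-{[(1R,2R,4aS,8aS)-1,2,4a,5-tetramethyl-1,2,3,4,4a,7,8,8a-octahydronaphthalen-2-yl]methyl}cyclopent-2-ene-1-carboxylate | COC(=O)[C@@]1(O)C=C(OC)C(=O)[C@H]1C[C@@]1(C)CC[C@]2(C)C(C)=CCC[C@H]2[C@H]1C | target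

**Step count.** Total: 22 steps. Longest linear sequence: 19 steps (steps 3–7 and 9–22, from 5 and 6 to 32).

**Steps most likely to fail**

Step 22 (proposed new method). The copper catalyst may be sequestered as an unreactive hydroxyquinonate chelate, and facial discrimination at the migration terminus may be weak; a calibration run would settle the choice of ligand enantiomer. The fallback sets out from 31 and returns at 32. It gives up catalyst control: the benzilic ester rearrangement is run with NaOMe in MeOH at rt, which should give 32 together with its cyclopentenone-epimeric series. Compound 32 is then separated by preparative HPLC from the main expected contaminant, the (1S,5R)-diastereomer F1.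

Step 17. The cycloaddition at the quaternary diene terminus may be slow enough for the [1,5]-hydrogen shift of the (Z)-methyl diene, or thermal decomposition, to outrun it. The fallback sets out from 25 and returns at 27, and replaces the diene by a much more electron-rich one. MeTi(OiPr)3 adds to the enal to give the secondary allylic alcohol F2, and MnO2 gives the methyl enone F3. Kinetic silylation of the methyl group (TBSOTf, Et3N, CH2Cl2, −78 °C) gives the 2-silyloxy diene F4. This should undergo the same sulfolene-locked cycloaddition near 110 °C in toluene to give the silyl enol ether cycloadduct F5, with the enol ether fixed at C3=C4. CsF and PhNTf2 in DME convert it into the enol triflate F6, and Pd(OAc)2, PPh3, HCO2H and n-Bu3N in DMF at 60 °C reduce the triflate to the C3–H alkene 27.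

Step 19. The trisubstituted double bond may be saturated or may migrate on the nickel surface, or hydrogenolysis may stop halfway. The fallback sets out from 28 and returns at 29 without a hydrogenation catalyst. Lithium 4,4′-di-tert-butylbiphenylide in THF at −78 °C should cleave the C1–S bond at the more substituted carbon and, after protonation, give the primary thiol F7. Radical desulfurisation with P(OEt)3 and AIBN in benzene at 80 °C then removes the sulfur to give 29.

**Further compounds**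

F1 | step 22 | methyl (1S,5R)-1-hydroxy-3-methoxy-4-oxo-5-{[(1R,2R,4aS,8aS)-1,2,4a,5-tetramethyl-1,2,3,4,4a,7,8,8a-octahydronaphthalen-2-yl]methyl}cyclopent-2-ene-1-carboxylate | COC(=O)[C@]1(O)C=C(OC)C(=O)[C@@H]1C[C@@]1(C)CC[C@]2(C)C(C)=CCC[C@H]2[C@H]1C
F2 | step 17 | (3E,7R)-7-[(3R)-1,1-dioxo-2,3-dihydrothiophen-3-yl]-3,4,7-trimethyl-8-(2,3,5,6-tetramethoxyphenyl)oct-3-en-2-ol (carbinol epimers) | CC(O)/C(C)=C(\C)CC[C@](C)(Cc1c(OC)c(OC)cc(OC)c1OC)[C@H]1C=CS(=O)(=O)C1
F3 | step 17 | (3E,7R)-7-[(3R)-1,1-dioxo-2,3-dihydrothiophen-3-yl]-3,4,7-trimethyl-8-(2,3,5,6-tetramethoxyphenyl)oct-3-en-2-one | CC(=O)/C(C)=C(\C)CC[C@](C)(Cc1c(OC)c(OC)cc(OC)c1OC)[C@H]1C=CS(=O)(=O)C1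
F4 | step 17 | (3R)-3-[(2R,5E)-7-(tert-butyldimethylsilyloxy)-2,5,6-trimethyl-1-(2,3,5,6-tetramethoxyphenyl)octa-5,7-dien-2-yl]-2,3-dihydrothiophene 1,1-dioxide | C=C(O[Si](C)(C)C(C)(C)C)/C(C)=C(\C)CC[C@](C)(Cc1c(OC)c(OC)cc(OC)c1OC)[C@H]1C=CS(=O)(=O)C1
F5 | step 17 | tricyclic sulfone 27 bearing a tert-butyldimethylsilyloxy group on C3 (C3=C4 silyl enol ether) | COc1cc(OC)c(OC)c(C[C@@]2(C)CC[C@]3(C)C(C)=C(O[Si](C)(C)C(C)(C)C)C[C@@H]4[C@H]3[C@H]2CS4(=O)=O)c1OC
F6 | step 17 | tricyclic sulfone 27 bearing a trifluoromethanesulfonyloxy group on C3 (C3=C4 enol triflate) | COc1cc(OC)c(OC)c(C[C@@]2(C)CC[C@]3(C)C(C)=C(OS(=O)(=O)C(F)(F)F)C[C@@H]4[C@H]3[C@H]2CS4(=O)=O)c1OC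
F7 | step 19 | {(1R,2R,4aS,8aS)-2,4a,5-trimethyl-2-[(2,3,5,6-tetramethoxyphenyl)methyl]-1,2,3,4,4a,7,8,8a-octahydronaphthalen-1-yl}methanethiol | COc1cc(OC)c(OC)c(C[C@@]2(C)CC[C@]3(C)C(C)=CCC[C@H]3[C@H]2CS)c1OC
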